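The cyclohexene ring (C1 bears CH2OBz, C2 is the vinylic CH, C3–C6 carry the oxygens) is cut at C1=C2 and C4–C5. Both cuts fall between two allylic carbinol halves whose oxygens on C3 and C6 are cis across the ring, so one silicon atom can bridge them. The precursor is therefore a silaketal tetraene made from resolved (R)-2-(benzoyloxymethyl)penta-1,4-dien-3-ol and achiral penta-1,4-dien-3-ol. A double ring-closing metathesis forms both ring bonds in one operation (C4–C5 as a second alkene), selects one of two diastereotopic vinyl groups and so fixes C3. Bridge-directed osmylation, ligand-controlled benzoylation of O5 and desilylation finish the route.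

Key step: step 5

Remark: ring atoms are numbered as in the name of 14. The (S,S) ligand in step 7 rests on the assumption that it directs acylation to O5 of the cis-1,2-diol; if the sense is the reverse, the (R,R) ligand is used.

Step 1
Reactants: 1 2-bromoprop-2-en-1-ol; 2 acrolein
Product: 3 rac-2-methylidenepent-4-ene-1,3-diol
Conditions: CrCl2 (4 equiv), NiCl2 (2 mol %), DMF, 0 °C to rt
Reagents that add atoms: none
Why: Nozaki–Hiyama–Kishi reaction: zerovalent nickel inserts into the C–Br bond, transmetallation gives the alkenyl species of trivalent chromium, which adds 1,2 to acrolein and tolerates the free hydroxyl; the new carbinol centre is formed racemic and is resolved in step 3.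

Step 2
Reactants: 3 rac-2-methylidenepent-4-ene-1,3-diol
Product: 5 rac-(3-acetoxy-2-methylidenepent-4-en-1-yl) benzoate, via racemic monobenzoate 4 (not isolated)
Conditions: BzCl (1.05 equiv), pyridine, CH2Cl2, −40 °C; then Ac2O, DMAP (cat.), rt
Reagents that add atoms: benzoyl chloride, O=C(Cl)c1ccccc1; acetic anhydride, CC(=O)OC(C)=O
Why: Two-stage acylation in one flask: at −40 °C benzoyl chloride should esterify the primary allylic hydroxyl much faster than the hindered doubly allylic secondary one, which is then acetylated under DMAP catalysis (nucleophilic acyl transfer); the stereocentre stays racemic.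

Step 3
Reactants: 5 rac-(3-acetoxy-2-methylidenepent-4-en-1-yl) benzoate
Product: 6 [(3R)-3-hydroxy-2-methylidenepent-4-en-1-yl] benzoate
Conditions: immobilised Candida antarctica lipase B, phosphate buffer pH 7/MTBE, 30 °C, stopped near 45 % conversion
Reagents that add atoms: none
Why: Lipase-catalysed kinetic resolution by enantioselective ester hydrolysis: by the empirical size rule for lipases (vinyl in the medium pocket, the branched alkenyl group in the large pocket) the R acetate should be cleaved and the S acetate left, the primary benzoate being a poor lipase substrate; this fixes the stereocentre that becomes C6.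

Step 4
Reactants: 6 [(3R)-3-hydroxy-2-methylidenepent-4-en-1-yl] benzoate; 7 penta-1,4-dien-3-ol
Product: 9 [(3R)-2-methylidene-3-({[(penta-1,4-dien-3-yl)oxy]di(propan-2-yl)silyl}oxy)pent-4-en-1-yl] benzoate, via chlorosilane 8 (not isolated)
Conditions: iPr2SiCl2 (3 equiv), imidazole, CH2Cl2, 0 °C; excess silane evaporated; then 7 (1.5 equiv), imidazole, DMAP (cat.), DMF, rt
Reagents that add atoms: dichlorodi(propan-2-yl)silane, CC(C)[Si](Cl)(Cl)C(C)C
Why: Stepwise silyl ether formation (unsymmetrical silaketal synthesis): the alcohol is monosilylated by excess iPr2SiCl2, the excess is removed and the remaining Si–Cl bond is substituted by the second alcohol, which avoids the symmetrical bis-ethers; the carbinol stereocentre is not involved.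

Step 5
Reactants: 9 [(3R)-2-methylidene-3-({[(penta-1,4-dien-3-yl)oxy]di(propan-2-yl)silyl}oxy)pent-4-en-1-yl] benzoate
Product: 11 [(1S,5R)-3,3-di(propan-2-yl)-2,4-dioxa-3-silabicyclo[3.2.2]nona-6,8-dien-6-yl]methyl benzoate, via cis-silepine 10 (not isolated)
Conditions: second-generation Grubbs catalyst (10 mol %), 1,4-benzoquinone (20 mol %), toluene (0.003 M), 80 °C, ethylene (1 atm) for 1 h, then argon sparge
Reagents that add atoms: none
Why: Two consecutive olefin-metathesis cycles (metallacyclobutane formation and cycloreversion at the ruthenium alkylidene) run on one tethered tetraene: the faster one joins the vinyl group next to C6 to one vinyl group of the divinylcarbinyl ether (new C4=C5 bond), the second joins the 1,1-disubstituted alkene to the remaining vinyl group (new C1=C2 bond), each with loss of ethene. The closest known reactions are silaketal-tethered ring-closing metathesis to 4,7-dihydro-1,3,2-dioxasilepines and ring-closing metathesis of 1,4,7-trienes to cyclohexa-1,4-dienes. The first closure is a seven-membered ring closure through the O–Si–O tether; the second closes the six-membered carbocycle transannularly across that ring and gives the bridged bicyclo[3.2.2] diene. The only new stereocentre, C3, arises by selection between the two diastereotopic vinyl groups of the divinylcarbinyl unit and is controlled by the resolved C6 centre, because only the silepine with its two alkenyl groups cis can close again under a one-atom bridge. The step needs cis over trans pairing, ring closure over oligomerisation and no alkene migration: the initial ethylene atmosphere should let the unproductive trans silepine reopen, the tether and high dilution favour ring closure, two alkenes on the same carbinol cannot close on each other, and benzoquinone suppresses ruthenium hydride isomerisation of the doubly allylic C–H bonds.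

Step 6
Reactants: 11 [(1S,5R)-3,3-di(propan-2-yl)-2,4-dioxa-3-silabicyclo[3.2.2]nona-6,8-dien-6-yl]methyl benzoate
Product: 12 [(1R,5S,8R,9S)-8,9-dihydroxy-3,3-di(propan-2-yl)-2,4-dioxa-3-silabicyclo[3.2.2]non-6-en-6-yl]methyl benzoate
Conditions: OsO4 (2 mol %), NMO (1.1 equiv), acetone/H2O 8:1, 0 °C
Reagents that add atoms: osmium tetroxide, O=[Os](=O)(=O)=O; N-methylmorpholine N-oxide, C[N+]1([O-])CCOCC1; water, O
Why: Upjohn dihydroxylation: OsO4 should add suprafacially to the 1,2-disubstituted C4=C5 alkene from the face turned away from the O–Si–O bridge, which sets C4 and C5 cis to each other and trans to O3 and O6, while the C1=C2 alkene is slowed by its third substituent and allylic benzoate and, after the first addition, by the new hydroxyls on its only open face.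

Step 7
Reactants: 12 [(1R,5S,8R,9S)-8,9-dihydroxy-3,3-di(propan-2-yl)-2,4-dioxa-3-silabicyclo[3.2.2]non-6-en-6-yl]methyl benzoate
Product: 13 [(1R,5S,8R,9S)-9-(benzoyloxy)-8-hydroxy-3,3-di(propan-2-yl)-2,4-dioxa-3-silabicyclo[3.2.2]non-6-en-6-yl]methyl benzoate
Conditions: BzCl (1.05 equiv), CuCl2 (5 mol %), (S,S)-Ph-BOX (5 mol %), iPr2NEt (1.1 equiv), CH2Cl2, 0 °C
Reagents that add atoms: benzoyl chloride, O=C(Cl)c1ccccc1
Why: Catalytic site-selective monobenzoylation of a cis-1,2-diol through a chiral chelate of divalent copper with a bis(oxazoline) (the reaction type used to desymmetrise meso-1,2-diols): the diol is locally almost mirror-symmetric, so the ligand antipode and not the substrate should decide which hydroxyl reacts, here O5; no stereocentre is formed.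

Step 8
Reactants: 13 [(1R,5S,8R,9S)-9-(benzoyloxy)-8-hydroxy-3,3-di(propan-2-yl)-2,4-dioxa-3-silabicyclo[3.2.2]non-6-en-6-yl]methyl benzoate
Product: 14 [(3R,4S,5R,6S)-5-(benzoyloxy)-3,4,6-trihydroxycyclohex-1-en-1-yl]methyl benzoate
Conditions: HF·pyridine, pyridine/THF, 0 °C to rt
Reagents that add atoms: none
Why: Fluoride-induced cleavage of the dialkoxysilane (desilylation): the silicon bridge leaves as iPr2SiF2 under mildly acidic conditions that keep both benzoates in place and should not promote benzoyl migration to the cis hydroxyl on C4; no stereocentre is touched.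

Compound list
1 | 2-bromoprop-2-en-1-ol | C=C(Br)CO | starting material
2 | acrolein (prop-2-enal) | C=CC=O | starting material
3 | rac-2-methylidenepent-4-ene-1,3-diol | C=CC(O)C(=C)CO | intermediate
4 | rac-(3-hydroxy-2-methylidenepent-4-en-1-yl) benzoate | C=CC(O)C(=C)COC(=O)c1ccccc1 | intermediate
5 | rac-(3-acetoxy-2-methylidenepent-4-en-1-yl) benzoate | C=CC(OC(C)=O)C(=C)COC(=O)c1ccccc1 | intermediate
6 | [(3R)-3-hydroxy-2-methylidenepent-4-en-1-yl] benzoate | C=C[C@@H](O)C(=C)COC(=O)c1ccccc1 | intermediate
7 | penta-1,4-dien-3-ol | C=CC(O)C=C | starting material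
8 | [(3R)-3-{[chlorodi(propan-2-yl)silyl]oxy}-2-methylidenepent-4-en-1-yl] benzoate | C=C[C@@H](O[Si](Cl)(C(C)C)C(C)C)C(=C)COC(=O)c1ccccc1 | intermediate
9 | [(3R)-2-methylidene-3-({[(penta-1,4-dien-3-yl)oxy]di(propan-2-yl)silyl}oxy)pent-4-en-1-yl] benzoate | C=C[C@@H](O[Si](C(C)C)(C(C)C)OC(C=C)C=C)C(=C)COC(=O)c1ccccc1 | intermediate
10 | 2-[(4R,7R)-7-ethenyl-2,2-di(propan-2-yl)-4,7-dihydro-1,3,2-dioxasilepin-4-yl]prop-2-en-1-yl benzoate (4,7-cis) | C=C[C@@H]1C=C[C@H](C(=C)COC(=O)c2ccccc2)O[Si](C(C)C)(C(C)C)O1 | intermediate
11 | [(1S,5R)-3,3-di(propan-2-yl)-2,4-dioxa-3-silabicyclo[3.2.2]nona-6,8-dien-6-yl]methyl benzoate | O=C(OCC1=C[C@@H]2C=C[C@H]1O[Si](C(C)C)(C(C)C)O2)c1ccccc1 | intermediate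
12 | [(1R,5S,8R,9S)-8,9-dihydroxy-3,3-di(propan-2-yl)-2,4-dioxa-3-silabicyclo[3.2.2]non-6-en-6-yl]methyl benzoate | O=C(OCC1=C[C@@H]2[C@H](O)[C@H](O)[C@H]1O[Si](C(C)C)(C(C)C)O2)c1ccccc1 | intermediate
13 | [(1R,5S,8R,9S)-9-(benzoyloxy)-8-hydroxy-3,3-di(propan-2-yl)-2,4-dioxa-3-silabicyclo[3.2.2]non-6-en-6-yl]methyl benzoate | O=C(OCC1=C[C@@H]2[C@H](O)[C@H](OC(=O)c3ccccc3)[C@H]1O[Si](C(C)C)(C(C)C)O2)c1ccccc1 | intermediate
14 | [(3R,4S,5R,6S)-5-(benzoyloxy)-3,4,6-trihydroxycyclohex-1-en-1-yl]methyl benzoate | O=C(OCC1=C[C@@H](O)[C@H](O)[C@H](OC(=O)c2ccccc2)[C@H]1O)c1ccccc1 | target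

Total step count: 8. Longest linear sequence: 8 steps (1 to 14).

Steps most likely to fail

Step 5. The second, bridging closure may stall at the monocyclic silepine, and material may be lost through the trans-configured silepine or through intermolecular metathesis. The fallback closes the two ring bonds in separate operations. It sets out from 9: the first-generation Grubbs catalyst, which engages only the monosubstituted vinyl groups, should give the cis-silepine 10 as an isolated compound (the trans isomer is separated). Bu4NF buffered with AcOH then cuts the tether to the Z-triene diol [(3R,4Z,6R)-3,6-dihydroxy-2-methylideneocta-4,7-dien-1-yl] benzoate F1. Ring-closing metathesis of this 1,4,7-triene (second-generation Hoveyda–Grubbs catalyst, 1,4-benzoquinone, CH2Cl2, 40 °C) closes the unbridged six-membered ring to the cis-dienediol [(3S,6R)-3,6-dihydroxycyclohexa-1,4-dien-1-yl]methyl benzoate F2. iPr2Si(OTf)2 and 2,6-lutidine bridge the cis-diol, and the route is rejoined at 11.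

Step 7. Site selection between the two hydroxyls of the nearly mirror-symmetric cis-diol may be poor with either ligand antipode, or the benzoyl group may migrate from O5 to O4 under the amine base. The fallback replaces catalyst control by stereoelectronic control. It sets out from 12: HF·pyridine removes the silicon bridge first to give the tetrol [(3R,4S,5R,6S)-3,4,5,6-tetrahydroxycyclohex-1-en-1-yl]methyl benzoate F3. PhC(OMe)3 with CSA should form a cyclic orthoester on the only cis-diol, giving the 4,5-O-(α-methoxybenzylidene) orthobenzoate F4. Brief treatment with aqueous AcOH opens such orthoesters to the axial ester and the equatorial alcohol. A(1,2) strain between the C1 substituent and O6 should favour the half-chair with O6 pseudoaxial, in which O5 is axial and O4 equatorial, so the benzoate should end on O5. The fallback comes back to the route at 14.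

Step 6. Osmylation of the trisubstituted C1=C2 alkene may compete with that of C4=C5, or both alkenes may be oxidised. The fallback deactivates the C1=C2 alkene as an enal before the oxidation. It sets out from 11: K2CO3 (cat.) in MeOH at 0 °C removes the benzoate to give [(1S,5R)-3,3-di(propan-2-yl)-2,4-dioxa-3-silabicyclo[3.2.2]nona-6,8-dien-6-yl]methanol F5. MnO2 oxidises the allylic alcohol to (1S,5R)-3,3-di(propan-2-yl)-2,4-dioxa-3-silabicyclo[3.2.2]nona-6,8-diene-6-carbaldehyde F6. OsO4/NMO should then attack only the electron-rich C4=C5 alkene, anti to the bridge, to give (1R,5S,8R,9S)-8,9-dihydroxy-3,3-di(propan-2-yl)-2,4-dioxa-3-silabicyclo[3.2.2]non-6-ene-6-carbaldehyde F7. Luche reduction (NaBH4, CeCl3·7H2O, MeOH, −40 °C) returns the allylic alcohol [(1R,5S,8R,9S)-8,9-dihydroxy-3,3-di(propan-2-yl)-2,4-dioxa-3-silabicyclo[3.2.2]non-6-en-6-yl]methanol F8. BzCl with 2,4,6-collidine at −40 °C should benzoylate the primary hydroxyl selectively, and the route is rejoined at 12.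

Further compounds
F1 | step 5 | [(3R,4Z,6R)-3,6-dihydroxy-2-methylideneocta-4,7-dien-1-yl] benzoate | C=C[C@@H](O)/C=C\[C@H](C(=C)COC(=O)c1ccccc1)O
F2 | step 5 | [(3S,6R)-3,6-dihydroxycyclohexa-1,4-dien-1-yl]methyl benzoate | O=C(OCC1=C[C@@H](O)C=C[C@H]1O)c1ccccc1
F3 | step 7 | [(3R,4S,5R,6S)-3,4,5,6-tetrahydroxycyclohex-1-en-1-yl]methyl benzoate | O=C(OCC1=C[C@@H](O)[C@H](O)[C@H](O)[C@H]1O)c1ccccc1
F4 | step 7 | 4,5-O-(α-methoxybenzylidene) orthobenzoate of F3 (2-methoxy-2-phenyl-1,3-dioxolane fused at C4 and C5) | O=C(OCC1=C[C@@H](O)[C@H](OC2(OC)c3ccccc3)[C@H](O2)[C@H]1O)c1ccccc1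
F5 | step 6 | [(1S,5R)-3,3-di(propan-2-yl)-2,4-dioxa-3-silabicyclo[3.2.2]nona-6,8-dien-6-yl]methanol | OCC1=C[C@@H]2C=C[C@H]1O[Si](C(C)C)(C(C)C)O2
F6 | step 6 | (1S,5R)-3,3-di(propan-2-yl)-2,4-dioxa-3-silabicyclo[3.2.2]nona-6,8-diene-6-carbaldehyde | O=CC1=C[C@@H]2C=C[C@H]1O[Si](C(C)C)(C(C)C)O2
F7 | step 6 | (1R,5S,8R,9S)-8,9-dihydroxy-3,3-di(propan-2-yl)-2,4-dioxa-3-silabicyclo[3.2.2]non-6-ene-6-carbaldehyde | O=CC1=C[C@@H]2[C@H](O)[C@H](O)[C@H]1O[Si](C(C)C)(C(C)C)O2
F8 | step 6 | [(1R,5S,8R,9S)-8,9-dihydroxy-3,3-di(propan-2-yl)-2,4-dioxa-3-silabicyclo[3.2.2]non-6-en-6-yl]methanol | OCC1=C[C@@H]2[C@H](O)[C@H](O)[C@H]1O[Si](C(C)C)(C(C)C)O2
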